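**Plan**

1. Retrosynthesis: remove the two acetyl groups (O2, O15); trace C9–H and the C7=C8 alkene back, through two allylic transpositions, to a C9 ketone plus the C11–C15 chain as an alkyllithium (cut C9–C11); remove O2/O3 to a C2=C3 alkene; cut C3–C4 (ring A); cut C10–C1 and C10–CH3 to reach (S)-carvone.
2. Forward: (S)-carvone supplies ring B; C10 is made quaternary by methylation, then allylation with a (Z)-3-silylallyl bromide; ring A is closed last by a vinylsilane-terminated cation–olefin cyclisation; dihydroxylation, side-chain addition, oxidative then reductive 1,3-transposition, deprotection and diacetylation follow.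
3. Enabling feature: on ring B the isopropenyl group at C5 (it becomes C4 and both C4 methyl groups) and the arm C1–C2=C3–Si at C10 are trans, so the C4 cation reaches C3 through a chair and a trans-decalin results; silicon on C3 fixes the new alkene at C2=C3, where the diol is needed.
4. Stereochemistry: C5 from (S)-carvone; C10 by alkylation anti to the isopropenyl group; C2 and C3 by OsO4 addition anti to the axial C4 and C10 methyl groups; C9 by suprafacial hydrogen delivery within a C7 diazene; C13 from (R)-methyl hydrogen 3-methylglutarate.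

Key step: step 5

Remark on the chemistry: positions are given in labdane numbering (C1–C20); compounds 1, 4 and 14 are taken as commercial, enantiopure where chiral, and 6 is carried forward with its minor C6 epimer because that centre is re-enolised in step 4.

**Route**

Step 1
Reactants: 1 3-(trimethylsilyl)prop-2-yn-1-ol
Product: 2 (Z)-3-(trimethylsilyl)prop-2-en-1-ol
Conditions: H2 (1 atm), Ni(OAc)2·4H2O/NaBH4 (nickel boride), ethylenediamine, EtOH, rt
Reagents that add atoms: none
Why: cis-selective catalytic semihydrogenation of the silylalkyne over amine-poisoned nickel boride should deliver both hydrogens syn and stop at the (Z)-vinylsilane.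

Step 2
Reactants: 2 (Z)-3-(trimethylsilyl)prop-2-en-1-ol
Product: 3 (Z)-(3-bromoprop-1-en-1-yl)trimethylsilane
Conditions: CBr4, PPh3, CH2Cl2, 0 °C
Reagents that add atoms: carbon tetrabromide, BrC(Br)(Br)Br
Why: Appel bromination under neutral conditions should convert the primary allylic alcohol to the bromide by SN2 displacement without touching the vinylsilane or its Z geometry.

Step 3
Reactants: 4 (S)-carvone
Product: 6 (5S,6R)-2,6-dimethyl-5-(prop-1-en-2-yl)cyclohex-2-en-1-one, via lithium dienolate 5 (not isolated)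
Conditions: LiN(i-Pr)2, THF, −78 °C; MeI, −78 → 0 °C
Reagents that add atoms: iodomethane, CI
Why: kinetic deprotonation at C6 and SN2 methylation of the cross-conjugated enolate (enolate alkylation) should give mainly the trans isomer; the new centre is erased again in step 4.

Step 4
Reactants: 6 (5S,6R)-2,6-dimethyl-5-(prop-1-en-2-yl)cyclohex-2-en-1-one; 3 (Z)-(3-bromoprop-1-en-1-yl)trimethylsilane
Product: 8 (5R,6R)-2,6-dimethyl-5-(prop-1-en-2-yl)-6-[(2Z)-3-(trimethylsilyl)prop-2-en-1-yl]cyclohex-2-en-1-one, via lithium enolate 7 (not isolated)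
Conditions: LiN(i-Pr)2, THF, −78 °C; then 3, DMPU, −78 → 0 °C
Reagents that add atoms: none
Why: alkylation of the tetrasubstituted enolate with the allylic bromide (enolate alkylation) should occur anti to the adjacent isopropenyl group, setting the quaternary carbon (future C10) with the methyl cis and the silylallyl arm trans to the isopropenyl group.

Step 5
Reactants: 8 (5R,6R)-2,6-dimethyl-5-(prop-1-en-2-yl)-6-[(2Z)-3-(trimethylsilyl)prop-2-en-1-yl]cyclohex-2-en-1-one
Product: 11 (4aR,8aR)-2,5,5,8a-tetramethyl-4a,5,8,8a-tetrahydronaphthalen-1(4H)-one, via tertiary carbocation 9 (not isolated), via beta-silyl carbocation 10 (not isolated)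
Conditions: CF3CO2H (5 equiv), CH2Cl2, 0 °C to rt
Reagents that add atoms: none
Why: Protonation of the 1,1-disubstituted isopropenyl alkene gives the tertiary cation at C4, which is attacked by the silicon-bearing carbon C3 of the (Z)-vinylsilane because the charge developing at C2 is stabilised by the β C–Si bond; loss of the silyl group to trifluoroacetate then leaves the alkene at C2=C3. The closest known reaction type is the vinylsilane-terminated cation–olefin cyclisation (ipso substitution of a vinylsilane by a carbocation). Ring A is closed in the 6-endo-trig mode with respect to the vinylsilane, through a chair-like transition state in which C4 and C1 are both equatorial on ring B. No new stereocentre is created: the trans ring fusion is dictated by the C5 and C10 centres already present, and C4 becomes the gem-dimethyl quaternary carbon. The step needs chemoselective protonation, secured by the higher nucleophilicity of the isopropenyl group over the 1,2-disubstituted vinylsilane and the deactivated enone alkene, and attack at C3 instead of C2, secured by the β-silicon effect, by six- over five-membered ring formation and by the Z geometry that places silicon where the new bond must form.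

Step 6
Reactants: 11 (4aR,8aR)-2,5,5,8a-tetramethyl-4a,5,8,8a-tetrahydronaphthalen-1(4H)-one
Product: 12 (4aR,6R,7S,8aR)-6,7-dihydroxy-2,5,5,8a-tetramethyl-4a,5,6,7,8,8a-hexahydronaphthalen-1(4H)-one
Conditions: OsO4 (2 mol %), N-methylmorpholine N-oxide (1.2 equiv), acetone/H2O (8:1), 0 °C → rt
Reagents that add atoms: OsO4 (catalyst that transfers the oxygens), O=[Os](=O)(=O)=O; N-methylmorpholine N-oxide, C[N+]1([O-])CCOCC1; water, O
Why: Upjohn dihydroxylation should select the isolated cis-disubstituted C2=C3 alkene over the electron-poor enone alkene and add both oxygens syn from the face opposite the axial C4 and C10 methyl groups, setting C2 (equatorial O) and C3 (axial O).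

Step 7
Reactants: 12 (4aR,6R,7S,8aR)-6,7-dihydroxy-2,5,5,8a-tetramethyl-4a,5,6,7,8,8a-hexahydronaphthalen-1(4H)-one
Product: 13 2,3-O-isopropylidene acetal (acetonide) of 12
Conditions: Me2C(OMe)2, pyridinium p-toluenesulfonate (cat.), CH2Cl2, rt
Reagents that add atoms: 2,2-dimethoxypropane, COC(C)(C)OC
Why: acid-catalysed transketalisation should tie the cis-diol up as the five-membered acetonide, which tolerates the organolithium, chromium, hydride and Mitsunobu steps that follow.

Step 8
Reactants: 14 (R)-5-methoxy-3-methyl-5-oxopentanoic acid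
Product: 15 methyl (R)-5-hydroxy-3-methylpentanoate
Conditions: BH3·SMe2, THF, 0 °C → rt; then MeOH
Reagents that add atoms: none
Why: borane reduces a free carboxylic acid much faster than an ester (chemoselective acid reduction), so the acid end (future C15) should become the primary alcohol while the ester end and the stereocentre stay untouched.

Step 9
Reactants: 15 methyl (R)-5-hydroxy-3-methylpentanoate
Product: 16 methyl (R)-5-[(tert-butyldimethylsilyl)oxy]-3-methylpentanoate
Conditions: TBSCl, imidazole, CH2Cl2, 0 °C → rt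
Reagents that add atoms: tert-butyldimethylsilyl chloride, CC(C)(C)[Si](C)(C)Cl
Why: silyl ether formation at the primary alcohol should prevent lactonisation and protect O15 through the organolithium step.

Step 10
Reactants: 16 methyl (R)-5-[(tert-butyldimethylsilyl)oxy]-3-methylpentanoate
Product: 17 (S)-5-[(tert-butyldimethylsilyl)oxy]-3-methylpentan-1-ol
Conditions: LiAlH4, Et2O, 0 °C
Reagents that add atoms: none
Why: hydride reduction of the ester should give the primary alcohol (future C11) without affecting the silyl ether.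

Step 11
Reactants: 17 (S)-5-[(tert-butyldimethylsilyl)oxy]-3-methylpentan-1-ol
Product: 18 (R)-tert-butyl[(5-iodo-3-methylpentyl)oxy]dimethylsilane
Conditions: I2, PPh3, imidazole, CH2Cl2, 0 °C → rt
Reagents that add atoms: iodine, II
Why: Appel-type iodination should convert the primary alcohol to the iodide by SN2 displacement, two carbons away from the stereocentre.

Step 12
Reactants: 18 (R)-tert-butyl[(5-iodo-3-methylpentyl)oxy]dimethylsilane; 13 2,3-O-isopropylidene acetal (acetonide) of 12
Product: 20 15-O-TBS 2,3-O-isopropylidene labd-7-ene-2,3,9,15-tetrol (9-OH on the C10-methyl face), via alkyllithium 19 (not isolated)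
Conditions: t-BuLi (2.1 equiv), Et2O, −78 °C; then 13, −78 → 0 °C; H2O
Reagents that add atoms: none
Why: lithium–iodine exchange followed by 1,2-addition of the primary alkyllithium to the hindered enone carbonyl (organolithium carbonyl addition) should form the C9–C11 bond from the face opposite the axial C10 methyl; the C9 configuration is of no consequence because C9 becomes sp2 in step 13.

Step 13
Reactants: 20 15-O-TBS 2,3-O-isopropylidene labd-7-ene-2,3,9,15-tetrol
Product: 23 15-O-TBS 2,3-O-isopropylidene 2,3,15-trihydroxylabd-8-en-7-one, via tertiary chlorochromate ester 21 (not isolated), via transposed chlorochromate ester 22 (not isolated)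
Conditions: [C5H5NH][CrO3Cl] (pyridinium chlorochromate, 3 equiv), NaOAc, 4 Å molecular sieves, CH2Cl2, rt
Reagents that add atoms: pyridinium chlorochromate, [O-][Cr](=O)(=O)Cl.c1cc[nH+]cc1
Why: Babler–Dauben oxidative 1,3-transposition: the tertiary allylic chromate ester undergoes [3,3]-sigmatropic shift to the secondary allylic ester, which is oxidised to the enone, moving oxygen from C9 to C7 and the alkene to C8=C9.

Step 14
Reactants: 23 15-O-TBS 2,3-O-isopropylidene 2,3,15-trihydroxylabd-8-en-7-one
Product: 24 15-O-TBS 2,3-O-isopropylidene labd-8-ene-2,3,7,15-tetrol (7-OH on the C10-methyl face)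
Conditions: NaBH4, CeCl3·7H2O, MeOH, −40 → 0 °C
Reagents that add atoms: none
Why: Luche reduction should give clean 1,2-reduction, with hydride entering axially from the face opposite the C10 methyl so that the C7 hydroxyl is pseudo-equatorial and on the C10-methyl face.

Step 15
Reactants: 24 15-O-TBS 2,3-O-isopropylidene labd-8-ene-2,3,7,15-tetrol
Product: 27 15-O-TBS 2,3-O-isopropylidene labd-7-ene-2,3,15-triol, via N-sulfonyl hydrazine adduct 25 (not isolated), via allylic diazene 26 (not isolated)
Conditions: 2-O2NC6H4SO2NHNH2, PPh3, EtO2CN=NCO2Et, N-methylmorpholine, −30 °C; then rt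
Reagents that add atoms: none
Why: reductive 1,3-transposition of the allylic alcohol: Mitsunobu displacement by the sulfonylhydrazide inverts C7, loss of arenesulfinic acid gives the monoalkyl diazene, and its retro-ene loss of N2 delivers hydrogen suprafacially to C9 on the face opposite the C10 methyl, setting C9 (side chain equatorial) and returning the alkene to C7=C8.

Step 16
Reactants: 27 15-O-TBS 2,3-O-isopropylidene labd-7-ene-2,3,15-triol
Product: 28 (2S,3R,5S,9R,10S,13S)-labd-7-ene-2,3,15-triol
Conditions: HCl (2 M aq.)/THF (1:2), rt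
Reagents that add atoms: none
Why: aqueous acid should hydrolyse the acetonide and the primary silyl ether in one operation (acetal hydrolysis and desilylation) under conditions too mild to isomerise the trisubstituted alkene.

Step 17
Reactants: 28 (2S,3R,5S,9R,10S,13S)-labd-7-ene-2,3,15-triol
Product: 29 (2S,3R,5S,9R,10S,13S)-3-hydroxylabd-7-ene-2,15-diyl diacetate
Conditions: Ac2O (2.2 equiv), pyridine, 0 °C → rt
Reagents that add atoms: acetic anhydride, CC(=O)OC(C)=O
Why: acetylation without an acyl-transfer catalyst (site-selective esterification) should take the primary C15 hydroxyl and the equatorial C2 hydroxyl and leave the axial, neopentyl C3 hydroxyl next to the C4 gem-dimethyl group free.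

**Compound list**

1 | 3-(trimethylsilyl)prop-2-yn-1-ol | C[Si](C)(C)C#CCO | starting material
2 | (Z)-3-(trimethylsilyl)prop-2-en-1-ol | C[Si](C)(C)/C=C\CO | intermediate
3 | (Z)-(3-bromoprop-1-en-1-yl)trimethylsilane | C[Si](C)(C)/C=C\CBr | intermediate
4 | (S)-carvone, (5S)-2-methyl-5-(prop-1-en-2-yl)cyclohex-2-en-1-one | O=C1C(C)=CC[C@@H](C1)C(C)=C | starting material
5 | lithium dienolate of 4 (O–Li on C1, C1=C6 and C2=C3, C5 unchanged) | [Li]OC1=C[C@H](CC=C1C)C(C)=C | intermediate (not isolated)
6 | (5S,6R)-2,6-dimethyl-5-(prop-1-en-2-yl)cyclohex-2-en-1-one (trans-6-methylcarvone) | O=C1C(C)=CC[C@@H]([C@H]1C)C(C)=C | intermediate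
7 | lithium enolate of 6 (O–Li on C1, C1=C6 tetrasubstituted) | [Li]OC1=C(C)[C@H](CC=C1C)C(C)=C | intermediate (not isolated)
8 | (5R,6R)-2,6-dimethyl-5-(prop-1-en-2-yl)-6-[(2Z)-3-(trimethylsilyl)prop-2-en-1-yl]cyclohex-2-en-1-one (silylallyl arm trans to isopropenyl) | O=C1C(C)=CC[C@@H]([C@@]1(C)C/C=C\[Si](C)(C)C)C(C)=C | intermediate
9 | tertiary carbocation from 8 (2-propyl cation on C5, future C4) | O=C1C(C)=CC[C@@H]([C@@]1(C)C/C=C\[Si](C)(C)C)[C+](C)C | intermediate (not isolated)
10 | beta-silyl carbocation (ring A closed, SiMe3 on C3, cation at C2; C3 configuration lost on desilylation) | O=C1C(C)=CC[C@@H]2C(C)(C)C([Si](C)(C)C)[CH+]C[C@@]12C | intermediate (not isolated)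
11 | (4aR,8aR)-2,5,5,8a-tetramethyl-4a,5,8,8a-tetrahydronaphthalen-1(4H)-one (trans-fused; 9-oxo, C2=C3 and C7=C8 alkenes) | O=C1C(C)=CC[C@@H]2C(C)(C)C=CC[C@@]12C | intermediate
12 | (4aR,6R,7S,8aR)-6,7-dihydroxy-2,5,5,8a-tetramethyl-4a,5,6,7,8,8a-hexahydronaphthalen-1(4H)-one (cis-2,3-diol anti to the C10 methyl) | O=C1C(C)=CC[C@@H]2C(C)(C)[C@@H](O)[C@@H](O)C[C@@]12C | intermediate
13 | 2,3-O-isopropylidene acetal (acetonide) of 12 | O=C1C(C)=CC[C@@H]2C(C)(C)[C@H]3OC(C)(C)O[C@H]3C[C@@]12C | intermediate
14 | (R)-5-methoxy-3-methyl-5-oxopentanoic acid, (R)-methyl hydrogen 3-methylglutarate | OC(=O)C[C@@H](C)CC(=O)OC | starting material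
15 | methyl (R)-5-hydroxy-3-methylpentanoate | OCC[C@@H](C)CC(=O)OC | intermediate
16 | methyl (R)-5-[(tert-butyldimethylsilyl)oxy]-3-methylpentanoate | CC(C)(C)[Si](C)(C)OCC[C@@H](C)CC(=O)OC | intermediate
17 | (S)-5-[(tert-butyldimethylsilyl)oxy]-3-methylpentan-1-ol | CC(C)(C)[Si](C)(C)OCC[C@@H](C)CCO | intermediate
18 | (R)-tert-butyl[(5-iodo-3-methylpentyl)oxy]dimethylsilane | CC(C)(C)[Si](C)(C)OCC[C@@H](C)CCI | intermediate
19 | (S)-5-[(tert-butyldimethylsilyl)oxy]-3-methylpentyllithium | CC(C)(C)[Si](C)(C)OCC[C@@H](C)CC[Li] | intermediate (not isolated)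
20 | 15-O-TBS 2,3-O-isopropylidene labd-7-ene-2,3,9,15-tetrol (9-OH on the C10-methyl face; other centres as in 29) | CC(C)(C)[Si](C)(C)OCC[C@@H](C)CC[C@@]1(O)C(C)=CC[C@@H]2C(C)(C)[C@H]3OC(C)(C)O[C@H]3C[C@@]12C | intermediate
21 | tertiary chlorochromate ester of 20 (at O9) | CC(C)(C)[Si](C)(C)OCC[C@@H](C)CC[C@@]1(O[Cr](=O)(=O)Cl)C(C)=CC[C@@H]2C(C)(C)[C@H]3OC(C)(C)O[C@H]3C[C@@]12C | intermediate (not isolated)
22 | transposed chlorochromate ester (at O7, C8=C9 alkene) | CC(C)(C)[Si](C)(C)OCC[C@@H](C)CCC1=C(C)[C@H](O[Cr](=O)(=O)Cl)C[C@@H]2C(C)(C)[C@H]3OC(C)(C)O[C@H]3C[C@@]12C | intermediate (not isolated)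
23 | 15-O-TBS 2,3-O-isopropylidene 2,3,15-trihydroxylabd-8-en-7-one | CC(C)(C)[Si](C)(C)OCC[C@@H](C)CCC1=C(C)C(=O)C[C@@H]2C(C)(C)[C@H]3OC(C)(C)O[C@H]3C[C@@]12C | intermediate
24 | 15-O-TBS 2,3-O-isopropylidene labd-8-ene-2,3,7,15-tetrol (7-OH on the C10-methyl face) | CC(C)(C)[Si](C)(C)OCC[C@@H](C)CCC1=C(C)[C@H](O)C[C@@H]2C(C)(C)[C@H]3OC(C)(C)O[C@H]3C[C@@]12C | intermediate
25 | N-(C7-yl)-N-(2-nitrobenzenesulfonyl)hydrazine from 24 (C7 inverted, N on the face opposite the C10 methyl) | CC(C)(C)[Si](C)(C)OCC[C@@H](C)CCC1=C(C)[C@@H](N(N)S(=O)(=O)c4ccccc4[N+](=O)[O-])C[C@@H]2C(C)(C)[C@H]3OC(C)(C)O[C@H]3C[C@@]12C | intermediate (not isolated)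
26 | allylic diazene (C7–N=NH) | CC(C)(C)[Si](C)(C)OCC[C@@H](C)CCC1=C(C)[C@@H](N=N)C[C@@H]2C(C)(C)[C@H]3OC(C)(C)O[C@H]3C[C@@]12C | intermediate (not isolated)
27 | 15-O-TBS 2,3-O-isopropylidene labd-7-ene-2,3,15-triol (all centres as in 29) | CC(C)(C)[Si](C)(C)OCC[C@@H](C)CC[C@@H]1C(C)=CC[C@@H]2C(C)(C)[C@H]3OC(C)(C)O[C@H]3C[C@@]12C | intermediate
28 | (2S,3R,5S,9R,10S,13S)-labd-7-ene-2,3,15-triol | OCC[C@@H](C)CC[C@@H]1C(C)=CC[C@@H]2C(C)(C)[C@@H](O)[C@@H](O)C[C@@]12C | intermediate
29 | (2S,3R,5S,9R,10S,13S)-3-hydroxylabd-7-ene-2,15-diyl diacetate | CC(=O)OCC[C@@H](C)CC[C@@H]1C(C)=CC[C@@H]2C(C)(C)[C@@H](O)[C@@H](OC(C)=O)C[C@@]12C | target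

**Step count**

Total step count: 17. Longest linear sequence: 12 steps (steps 1, 2, 4, 5, 6, 7, 12, 13, 14, 15, 16, 17); 11 steps from carvone.

**Steps most likely to fail and their fallbacks**

Step 5. The vinylsilane may lose silicon by protodesilylation, or the tertiary cation may undergo 1,2-hydride shift and elimination, before ring closure occurs. The fallback sets out from 6 and comes back to the route at 11. Alkylation of the enolate of 6 with propargyl bromide in place of 3 (same anti selectivity) would give (5R,6R)-2,6-dimethyl-5-(prop-1-en-2-yl)-6-(prop-2-yn-1-yl)cyclohex-2-en-1-one F1. Treatment with CF3SO3H in CH2Cl2 at −40 °C would protonate the isopropenyl group and let the terminal alkyne carbon (C3) close ring A, the C2 vinyl cation being captured by triflate to give (4aR,8aR)-2,5,5,8a-tetramethyl-1-oxo-1,4,4a,5,8,8a-hexahydronaphthalen-7-yl trifluoromethanesulfonate F2. Reduction of this alkenyl triflate with Pd(OAc)2/PPh3, Bu3N and HCO2H in DMF at 60 °C would give 11.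

Step 15. The SN2 Mitsunobu displacement at the hindered allylic carbinol may fail, with elimination to a diene taking over. The fallback sets out from 24 and comes back at 27. Formylation (HCO2H/Ac2O, pyridine, 0 °C) would give the 7-O-formate of 24 F3. Heating with Pd(OAc)2 and PBu3 in dioxane would form the π-allylpalladium formate on the face opposite the leaving group; after loss of CO2, hydride would pass from palladium to the more substituted terminus C9 on that same face, giving 27 with the same C9 configuration.

Step 17. Over-acetylation at the axial C3 hydroxyl, or acetyl migration between the cis oxygens, may erode the site selectivity. The fallback sets out from 27 and comes back at 29. Bu4NF in THF would remove only the silyl ether to give the 2,3-O-isopropylidene labd-7-ene-2,3,15-triol F4. Ac2O/pyridine with 4-(dimethylamino)pyridine would give its 15-acetate F5. Aqueous AcOH (80%) at 45 °C would remove the acetonide to give the labd-7-ene-2,3,15-triol 15-monoacetate F6. Bu2SnO in toluene at reflux with removal of water would form the 2,3-O-dibutylstannylene acetal F7, and AcCl at 0 °C would acylate its equatorial oxygen (O2) selectively, giving 29 after aqueous work-up.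

**Further compounds**

F1 | step 5 | (5R,6R)-2,6-dimethyl-5-(prop-1-en-2-yl)-6-(prop-2-yn-1-yl)cyclohex-2-en-1-one | O=C1C(C)=CC[C@@H]([C@@]1(C)CC#C)C(C)=C
F2 | step 5 | (4aR,8aR)-2,5,5,8a-tetramethyl-1-oxo-1,4,4a,5,8,8a-hexahydronaphthalen-7-yl trifluoromethanesulfonate | O=C1C(C)=CC[C@@H]2C(C)(C)C=C(OS(=O)(=O)C(F)(F)F)C[C@@]12C
F3 | step 15 | 7-O-formate of 24 | CC(C)(C)[Si](C)(C)OCC[C@@H](C)CCC1=C(C)[C@H](OC=O)C[C@@H]2C(C)(C)[C@H]3OC(C)(C)O[C@H]3C[C@@]12C
F4 | step 17 | 2,3-O-isopropylidene labd-7-ene-2,3,15-triol | OCC[C@@H](C)CC[C@@H]1C(C)=CC[C@@H]2C(C)(C)[C@H]3OC(C)(C)O[C@H]3C[C@@]12C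
F5 | step 17 | 2,3-O-isopropylidene labd-7-ene-2,3,15-triol 15-acetate | CC(=O)OCC[C@@H](C)CC[C@@H]1C(C)=CC[C@@H]2C(C)(C)[C@H]3OC(C)(C)O[C@H]3C[C@@]12C
F6 | step 17 | labd-7-ene-2,3,15-triol 15-monoacetate | CC(=O)OCC[C@@H](C)CC[C@@H]1C(C)=CC[C@@H]2C(C)(C)[C@@H](O)[C@@H](O)C[C@@]12C
F7 | step 17 | 2,3-O-dibutylstannylene acetal of F6 | CC(=O)OCC[C@@H](C)CC[C@@H]1C(C)=CC[C@@H]2C(C)(C)[C@H]3O[Sn](CCCC)(CCCC)O[C@H]3C[C@@]12C
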